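**Retrosynthetic overview** (lignan numbering: ring A = O–C7′–C8′–C8–C9; ring B = O–C7–C8–C8′–C9′; C8 is the carbinol carbon)
1. Target 19 ⇐ bis(benzyl ether) 18 by hydrogenolysis of the two phenol protecting groups.
2. 18 ⇐ monocyclic ketone 16: ring B is closed last through the C8–C7 bond by a Norrish–Yang-type photocyclisation, which makes the C–C bond, the tertiary C8–OH and the C7/C8 stereocentres in one operation.
3. Enabling feature: the vicinally dioxygenated pair C8(OH)–C7(H)(Ar)O of ring B, two carbons of like (acceptor) polarity, joined as radicals; the O–C9′–C8′ tether holds the benzylic ether C7–H bonds 1,5 to the ring-A carbonyl carbon C8, on the face cis to C9′.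
4. 16 ⇐ 15 ⇐ 13: ring A is made first by epoxidation and 5-endo ether closure (O–C9 bond) of a homoallylic alcohol, then C8 is oxidised; 13 ⇐ diol 9 + benzylic bromide 11.
5. 9 ⇐ Evans syn-aldol of crotonyl imide 4 with O-benzylvanillin 5 (sets C7′ and C8′). Ring order: A, then B.

Key step: step 8

Assumption: the SMILES is read as the cis-fused furofuran with both aryl groups exo, (7R,7′S,8S,8′R) in lignan numbering; compounds 1, 2, 5 and 10 are taken as commercial.

**Step 1**
Reactants: 1 (S)-4-benzyl-2-oxazolidinone; 2 (E)-crotonyl chloride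
Product: 4 (S)-4-benzyl-3-[(E)-but-2-enoyl]oxazolidin-2-one, via lithium oxazolidinide 3 (not isolated)
Conditions: n-BuLi, THF, −78 °C; then 2, −78 → 0 °C
Reagents that add atoms: none
Why: N-acylation of a lithiated oxazolidinone with an acid chloride is standard auxiliary loading; no stereocentre is formed and the auxiliary centre is untouched.

**Step 2**
Reactants: 4 (S)-4-benzyl-3-[(E)-but-2-enoyl]oxazolidin-2-one; 5 4-(benzyloxy)-3-methoxybenzaldehyde
Product: 8 (S)-4-benzyl-3-[(2S)-2-[(S)-[4-(benzyloxy)-3-methoxyphenyl](hydroxy)methyl]but-3-enoyl]oxazolidin-2-one, via boron dienolate 6 (not isolated), via boron aldolate 7 (not isolated)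
Conditions: Bu2BOTf, Et3N, CH2Cl2, −78 → 0 °C; then 5, −78 → 0 °C; then pH 7 buffer, MeOH, 30% H2O2, 0 °C
Reagents that add atoms: none
Why: Evans boron aldol in its deconjugative form: γ-deprotonation gives the (Z)-O-boron dienolate, which reacts at the α-carbon through a Zimmerman–Traxler chair on the face opposite the auxiliary benzyl group, so the syn α-vinyl β-hydroxy imide should form with C7′ (S) and C8′ set together.

**Step 3**
Reactants: 8 (S)-4-benzyl-3-[(2S)-2-[(S)-[4-(benzyloxy)-3-methoxyphenyl](hydroxy)methyl]but-3-enoyl]oxazolidin-2-one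
Product: 9 (1S,2R)-1-[4-(benzyloxy)-3-methoxyphenyl]-2-vinylpropane-1,3-diol
Conditions: LiBH4, MeOH (1 equiv), THF, 0 °C
Reagents that add atoms: none
Why: Reductive cleavage of the N-acyl oxazolidinone by hydride attack at the exocyclic carbonyl gives the primary alcohol and returns the auxiliary; vinyl group, benzyl ether and both stereocentres are not affected at 0 °C.

**Step 4**
Reactants: 10 4-(benzyloxy)-3-methoxybenzyl alcohol
Product: 11 4-(benzyloxy)-3-methoxybenzyl bromide
Conditions: PBr3 (0.4 equiv), Et2O, 0 °C; used at once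
Reagents that add atoms: phosphorus tribromide, BrP(Br)Br
Why: Bromination of a benzylic alcohol with PBr3 (displacement on the activated phosphite ester) is reliable; the aryl ethers are inert and the labile bromide is used without storage.

**Step 5**
Reactants: 9 (1S,2R)-1-[4-(benzyloxy)-3-methoxyphenyl]-2-vinylpropane-1,3-diol; 11 4-(benzyloxy)-3-methoxybenzyl bromide
Product: 13 (1S,2R)-1-[4-(benzyloxy)-3-methoxyphenyl]-2-({[4-(benzyloxy)-3-methoxybenzyl]oxy}methyl)but-3-en-1-ol, via stannylene acetal 12 (not isolated)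
Conditions: Bu2SnO, toluene, reflux (Dean–Stark); then 11, Bu4NI (cat.), toluene, 80 °C
Reagents that add atoms: none
Why: Regioselective Williamson-type O-alkylation through the dibutylstannylene acetal, in which the less hindered primary oxygen is the more nucleophilic one, so the benzylic secondary hydroxyl should stay free; no stereocentre is touched.

**Step 6**
Reactants: 13 (1S,2R)-1-[4-(benzyloxy)-3-methoxyphenyl]-2-({[4-(benzyloxy)-3-methoxybenzyl]oxy}methyl)but-3-en-1-ol
Product: 15 (4S,5S)-5-[4-(benzyloxy)-3-methoxyphenyl]-4-({[4-(benzyloxy)-3-methoxybenzyl]oxy}methyl)tetrahydrofuran-3-ol (both C3 epimers), via epoxide 14 (not isolated)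
Conditions: mCPBA, CH2Cl2, 0 °C → rt; then CSA (10 mol %), 0 °C
Reagents that add atoms: mCPBA (3-chloroperoxybenzoic acid), O=C(OO)c1cccc(Cl)c1
Why: Prilezhaev epoxidation of the terminal alkene followed by acid-catalysed 5-endo opening at the primary oxirane carbon by the C7′ hydroxyl (favoured over the strained 4-exo oxetane) should close ring A with C7′ and C8′ unchanged; the new carbinol centre forms as both epimers, which converge in step 7.

**Step 7**
Reactants: 15 (4S,5S)-5-[4-(benzyloxy)-3-methoxyphenyl]-4-({[4-(benzyloxy)-3-methoxybenzyl]oxy}methyl)tetrahydrofuran-3-ol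
Product: 16 (4R,5S)-5-[4-(benzyloxy)-3-methoxyphenyl]-4-({[4-(benzyloxy)-3-methoxybenzyl]oxy}methyl)dihydrofuran-3(2H)-one
Conditions: Dess–Martin periodinane, NaHCO3, CH2Cl2, 0 °C → rt; used without delay
Reagents that add atoms: none
Why: Dess–Martin oxidation works under buffered, non-basic conditions, which should avoid enolisation of the β-alkoxy ketone and with it epimerisation at C8′ or β-elimination (retro-oxa-Michael) that would endanger C7′.

**Step 8**
Reactants: 16 (4R,5S)-5-[4-(benzyloxy)-3-methoxyphenyl]-4-({[4-(benzyloxy)-3-methoxybenzyl]oxy}methyl)dihydrofuran-3(2H)-one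
Product: 18 (3R,3aS,6S,6aR)-3,6-bis[4-(benzyloxy)-3-methoxyphenyl]tetrahydro-1H,3H-furo[3,4-c]furan-3a(4H)-ol, via biradical 17 (not isolated)
Conditions: hν (medium-pressure Hg lamp, Pyrex, λ > 290 nm), degassed benzene (0.005 M), rt
Reagents that add atoms: none
Why: n→π* excitation of the ring-A ketone lets the carbonyl oxygen take a hydrogen from the benzylic ether CH2 (future C7) through a seven-membered transition state (1,6-H shift; the γ position is the ether oxygen, so no γ-hydrogen competes), giving the 1,5-biradical 17 (hydroxy-substituted C8 radical and α-alkoxybenzyl C7 radical), which collapses by radical–radical coupling to the C8–C7 bond. The closest known reaction type is the Norrish–Yang photocyclisation in its δ-hydrogen-abstraction form, by which β-alkoxy ketones, including benzyl ethers of 4-(hydroxymethyl)tetrahydrofuran-3-ones, give tetrahydrofuran-3-ols. Ring B closes as a five-membered ring by 1,5-biradical recombination (formally 5-exo attack of C7 on the former carbonyl carbon). C8 is controlled by C8′: the O–C9′ tether can deliver C7 only to the carbonyl face cis to C9′, so the ring fusion is cis and the hydroxyl ends up on the convex face (S); C7 is controlled in the closure by the biradical rotamer that keeps the aryl group exo, away from ring A (R). The step needs site-selective hydrogen transfer, cyclisation faster than α-cleavage and exo selectivity at C7: only the doubly activated (α-oxygen, electron-rich benzylic) C–H bonds can reach the carbonyl oxygen, a 1,5-biradical has no type II fragmentation channel, and the neutral medium leaves the base-sensitive C8′ and C7′ centres untouched.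

**Step 9**
Reactants: 18 (3R,3aS,6S,6aR)-3,6-bis[4-(benzyloxy)-3-methoxyphenyl]tetrahydro-1H,3H-furo[3,4-c]furan-3a(4H)-ol
Product: 19 (3R,3aS,6S,6aR)-3,6-bis(4-hydroxy-3-methoxyphenyl)tetrahydro-1H,3H-furo[3,4-c]furan-3a(4H)-ol (8-hydroxypinoresinol)
Conditions: H2 (1 atm), 10% Pd/C, EtOAc, rt; stopped after uptake of 2 equiv
Reagents that add atoms: none
Why: Hydrogenolysis of aryl benzyl ethers should be faster than cleavage of the ring benzylic C–O bonds of the furofuran under neutral, low-pressure conditions, and the absence of acid avoids epimerisation at C7 and C7′.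

**Compound list**
1 | (S)-4-benzyl-2-oxazolidinone | O=C1N[C@@H](Cc2ccccc2)CO1 | starting material
2 | (E)-crotonyl chloride | C/C=C/C(Cl)=O | starting material
3 | lithium salt of 1 (not isolated) | [Li+].O=C1[N-][C@@H](Cc2ccccc2)CO1 | intermediate
4 | (S)-4-benzyl-3-[(E)-but-2-enoyl]oxazolidin-2-one | C/C=C/C(=O)N1C(=O)OC[C@@H]1Cc1ccccc1 | intermediate
5 | 4-(benzyloxy)-3-methoxybenzaldehyde | COc1cc(C=O)ccc1OCc1ccccc1 | starting material
6 | (Z)-O-dibutylboron dienolate of 4 (not isolated) | C=C/C=C(\OB(CCCC)CCCC)N1C(=O)OC[C@@H]1Cc1ccccc1 | intermediate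
7 | dibutylboron aldolate of 8 (not isolated) | C=C[C@@H]([C@H](OB(CCCC)CCCC)c1ccc(OCc2ccccc2)c(OC)c1)C(=O)N1C(=O)OC[C@@H]1Cc1ccccc1 | intermediate
8 | (S)-4-benzyl-3-[(2S)-2-[(S)-[4-(benzyloxy)-3-methoxyphenyl](hydroxy)methyl]but-3-enoyl]oxazolidin-2-one | C=C[C@@H]([C@H](O)c1ccc(OCc2ccccc2)c(OC)c1)C(=O)N1C(=O)OC[C@@H]1Cc1ccccc1 | intermediate
9 | (1S,2R)-1-[4-(benzyloxy)-3-methoxyphenyl]-2-vinylpropane-1,3-diol | C=C[C@@H]([C@H](O)c1ccc(OCc2ccccc2)c(OC)c1)CO | intermediate
10 | 4-(benzyloxy)-3-methoxybenzyl alcohol | COc1cc(CO)ccc1OCc1ccccc1 | starting material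
11 | 4-(benzyloxy)-3-methoxybenzyl bromide | COc1cc(CBr)ccc1OCc1ccccc1 | intermediate
12 | 2,2-dibutyl-1,3,2-dioxastannane (stannylene acetal) of diol 9, (4S,5R)-4-aryl-5-vinyl (not isolated) | C=C[C@H]1[C@@H](c2ccc(OCc3ccccc3)c(OC)c2)O[Sn](CCCC)(CCCC)OC1 | intermediate
13 | (1S,2R)-1-[4-(benzyloxy)-3-methoxyphenyl]-2-({[4-(benzyloxy)-3-methoxybenzyl]oxy}methyl)but-3-en-1-ol | C=C[C@@H]([C@H](O)c1ccc(OCc2ccccc2)c(OC)c1)COCc1ccc(OCc2ccccc2)c(OC)c1 | intermediate
14 | oxirane of 13: (1S)-1-[4-(benzyloxy)-3-methoxyphenyl]-3-{[4-(benzyloxy)-3-methoxybenzyl]oxy}-2-(oxiran-2-yl)propan-1-ol, C1 and C2 as in 13, both oxirane epimers (not isolated) | C1OC1[C@@H]([C@H](O)c1ccc(OCc2ccccc2)c(OC)c1)COCc1ccc(OCc2ccccc2)c(OC)c1 | intermediate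
15 | (4S,5S)-5-[4-(benzyloxy)-3-methoxyphenyl]-4-({[4-(benzyloxy)-3-methoxybenzyl]oxy}methyl)tetrahydrofuran-3-ol, both C3 epimers | OC1CO[C@H](c2ccc(OCc3ccccc3)c(OC)c2)[C@H]1COCc1ccc(OCc2ccccc2)c(OC)c1 | intermediate
16 | (4R,5S)-5-[4-(benzyloxy)-3-methoxyphenyl]-4-({[4-(benzyloxy)-3-methoxybenzyl]oxy}methyl)dihydrofuran-3(2H)-one | O=C1CO[C@H](c2ccc(OCc3ccccc3)c(OC)c2)[C@H]1COCc1ccc(OCc2ccccc2)c(OC)c1 | intermediate
17 | 1,5-biradical from 16: C8 hydroxy-substituted ring radical and C7 α-alkoxybenzyl radical (not isolated) | O[C]1CO[C@H](c2ccc(OCc3ccccc3)c(OC)c2)[C@H]1CO[CH]c1ccc(OCc2ccccc2)c(OC)c1 | intermediate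
18 | (3R,3aS,6S,6aR)-3,6-bis[4-(benzyloxy)-3-methoxyphenyl]tetrahydro-1H,3H-furo[3,4-c]furan-3a(4H)-ol | COc1cc([C@H]2OC[C@]3(O)[C@@H](c4ccc(OCc5ccccc5)c(OC)c4)OC[C@H]23)ccc1OCc1ccccc1 | intermediate
19 | (3R,3aS,6S,6aR)-3,6-bis(4-hydroxy-3-methoxyphenyl)tetrahydro-1H,3H-furo[3,4-c]furan-3a(4H)-ol (8-hydroxypinoresinol) | COc1cc([C@H]2OC[C@]3(O)[C@@H](c4ccc(O)c(OC)c4)OC[C@H]23)ccc1O | target

**Step count:** 9 steps in total. Longest linear sequence: 8 steps (1, 2, 3, 5, 6, 7, 8, 9); step 4 is a one-step branch.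

**Steps most likely to fail**

Step 8 (photocyclisation). The excited α-alkoxy ketone may fragment by α-cleavage before hydrogen transfer, the electron-rich arenes may quench the excited state, or closure of the biradical may not discriminate well between exo and endo aryl at C7. Fallback: ring B is closed through the C7–O bond instead, setting out from ketone 16 and returning at 18.
- Bromide 11 and PPh3 (toluene, 80 °C) give [4-(benzyloxy)-3-methoxybenzyl]triphenylphosphonium bromide F1.
- Its ylide (KHMDS, THF, −78 → 0 °C) olefinates 16 in a Wittig reaction to the 4-benzylidene tetrahydrofuran F2 (E/Z mixture, both usable).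
- OsO4 (cat.), NMO, acetone–H2O should dihydroxylate the styrene from the face anti to the C8′ substituent, giving the diol F3 with the C8 hydroxyl trans to C9′.
- BF3·OEt2, 1,3,5-trimethoxybenzene (benzyl-cation scavenger), CH2Cl2, −40 → 0 °C ionises the p-alkoxybenzylic C7–OH. The ether oxygen on C9′ closes the five-membered ring with loss of its p-alkoxybenzyl group, the aryl group at the planar C7 cation taking the exo position, to give 18.

Step 6 (epoxidation and ring closure). The oxirane may open by the 4-exo path or with participation of the benzylic ether oxygen, or the peracid may attack the dialkoxyarenes. Fallback: ring A is closed by SN2 displacement of a sulfonate, setting out from 13 and returning at 15.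
- OsO4 (cat.), NMO, acetone–H2O gives the (3R,4S)-butane-1,2,4-triol F4 (both C2 epimers).
- TsCl (1.05 equiv), pyridine, 0 → 40 °C sulfonylates the primary hydroxyl to the primary tosylate F5.
- F5 closes in the same flask by 5-exo-tet Williamson displacement by the C7′ hydroxyl to give 15.

Step 5 (regioselective alkylation). Alkylation may also occur at the benzylic oxygen or twice. Fallback: the two hydroxyls are told apart by protection, setting out from aldol adduct 8 and returning at 13.
- TIPSOTf, 2,6-lutidine, CH2Cl2, 0 °C gives the silyl ether of the aldol adduct F6.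
- LiBH4, MeOH, THF, 0 °C removes the auxiliary to give the primary alcohol F7.
- NaH, 11, Bu4NI, THF–DMF, 0 °C gives the silyl-protected ether F8.
- TBAF, THF, 0 °C frees the C7′ hydroxyl to give 13.

**Further compounds**
F1 | step 8 | [4-(benzyloxy)-3-methoxybenzyl]triphenylphosphonium bromide | COc1cc(C[P+](c2ccccc2)(c2ccccc2)c2ccccc2)ccc1OCc1ccccc1.[Br-]
F2 | step 8 | (2S,3R)-2-[4-(benzyloxy)-3-methoxyphenyl]-4-[4-(benzyloxy)-3-methoxybenzylidene]-3-({[4-(benzyloxy)-3-methoxybenzyl]oxy}methyl)tetrahydrofuran (E/Z mixture) | COc1cc(C=C2CO[C@H](c3ccc(OCc4ccccc4)c(OC)c3)[C@H]2COCc2ccc(OCc3ccccc3)c(OC)c2)ccc1OCc1ccccc1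
F3 | step 8 | (3S,4R,5S)-5-[4-(benzyloxy)-3-methoxyphenyl]-3-{[4-(benzyloxy)-3-methoxyphenyl](hydroxy)methyl}-4-({[4-(benzyloxy)-3-methoxybenzyl]oxy}methyl)tetrahydrofuran-3-ol (both carbinol epimers) | COc1cc(C(O)[C@@]2(O)CO[C@H](c3ccc(OCc4ccccc4)c(OC)c3)[C@H]2COCc2ccc(OCc3ccccc3)c(OC)c2)ccc1OCc1ccccc1
F4 | step 6 | (3R,4S)-4-[4-(benzyloxy)-3-methoxyphenyl]-3-({[4-(benzyloxy)-3-methoxybenzyl]oxy}methyl)butane-1,2,4-triol (both C2 epimers) | OCC(O)[C@@H]([C@H](O)c1ccc(OCc2ccccc2)c(OC)c1)COCc1ccc(OCc2ccccc2)c(OC)c1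
F5 | step 6 | 1-O-(p-toluenesulfonyl) derivative of F4 | Cc1ccc(S(=O)(=O)OCC(O)[C@@H]([C@H](O)c2ccc(OCc3ccccc3)c(OC)c2)COCc2ccc(OCc3ccccc3)c(OC)c2)cc1
F6 | step 5 | (S)-4-benzyl-3-[(2S)-2-[(S)-[4-(benzyloxy)-3-methoxyphenyl](triisopropylsilyloxy)methyl]but-3-enoyl]oxazolidin-2-one | C=C[C@@H]([C@H](O[Si](C(C)C)(C(C)C)C(C)C)c1ccc(OCc2ccccc2)c(OC)c1)C(=O)N1C(=O)OC[C@@H]1Cc1ccccc1
F7 | step 5 | (2R)-2-[(S)-[4-(benzyloxy)-3-methoxyphenyl](triisopropylsilyloxy)methyl]but-3-en-1-ol | C=C[C@@H]([C@H](O[Si](C(C)C)(C(C)C)C(C)C)c1ccc(OCc2ccccc2)c(OC)c1)CO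
F8 | step 5 | triisopropylsilyl ether of 13 (C1 and C2 as in 13) | C=C[C@@H]([C@H](O[Si](C(C)C)(C(C)C)C(C)C)c1ccc(OCc2ccccc2)c(OC)c1)COCc1ccc(OCc2ccccc2)c(OC)c1
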